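**Plan**

- Retrosynthesis: the two ring B benzyl groups of target 1 come off last. Ring A is cut at C6–C1 and C2–C3 (with a C2H4 bridge restored), an Alder–Rickert disconnection to a 1-aryloxy-3-silyloxycyclohexa-1,3-diene and an oct-2-ynoate ester.
- The diene is cut at its vinyl C–O bond to a ring B phenol and a 3-chloroenone. The phenol goes back, through para-hydroxylation, O-benzylation, O-methylation, esterification and carboxylation, to olivetol 2.
- Forward: ring B is finished first on olivetol 2, then joined through its new phenolic oxygen to a six-membered enone, which is turned into the diene. Ring A is built last, around the carbon that already carries the ether oxygen.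
- Enabling feature: ring A is a resorcinol monoaryl ether (C4 OH, C6 OAr) whose two remaining adjacent carbons bear CO2Me (C1) and pentyl (C2). This is the pattern a 1-alkoxy-3-silyloxy diene and an alk-2-ynoate deliver after loss of ethylene.
- Stereochemistry: the target has no stereocentre. Only regiochemistry must be controlled (para-hydroxylation of ring B, kinetic enolisation, polarity-matched cycloaddition).

Key step: step 9

Assumption: MeOMgOCO2Me is taken to carboxylate olivetol 2 at the ring position flanked by a hydroxyl and the pentyl group, giving olivetolic acid 3; a fallback covers competing attack between the two hydroxyls.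

**Route**

Step 1
Reactants: 2 olivetol (5-pentylbenzene-1,3-diol)
Product: 3 olivetolic acid (2,4-dihydroxy-6-pentylbenzoic acid)
Conditions: MeOMgOCO2Me (2 M in DMF, excess), 120 °C, N2 sweep; then cold 2 M aq HCl
Reagents that add atoms: methyl magnesium carbonate (MeOMgOCO2Me), COC(=O)O[Mg]OC
Why: Magnesium-chelated ortho-carboxylation of a phenol (Stiles variant of the Kolbe-Schmitt reaction) is established for resorcinols, and the magnesium salicylate chelate holds the CO2 until the cold acidic quench.

Step 2
Reactants: 3 olivetolic acid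
Product: 4 benzyl olivetolate (benzyl 2,4-dihydroxy-6-pentylbenzoate)
Conditions: BnBr (1.05 equiv), KHCO3, DMF, rt
Reagents that add atoms: benzyl bromide, BrCc1ccccc1
Why: Hydrogencarbonate deprotonates only the carboxylic acid, so SN2 alkylation of the carboxylate gives the ester while both phenols stay free.

Step 3
Reactants: 4 benzyl olivetolate
Product: 5 benzyl 2-hydroxy-4-methoxy-6-pentylbenzoate
Conditions: MeI (1.1 equiv), K2CO3, acetone, rt to 40 °C
Reagents that add atoms: iodomethane, CI
Why: In this Williamson etherification the 2-hydroxyl is hydrogen-bonded to the ester carbonyl and reacts far more slowly than the free 4-hydroxyl, the usual selectivity of orsellinate-type esters.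

Step 4
Reactants: 5 benzyl 2-hydroxy-4-methoxy-6-pentylbenzoate
Product: 6 potassium 3-(benzyloxycarbonyl)-4-hydroxy-6-methoxy-2-pentylphenyl sulfate
Conditions: K2S2O8 (1.1 equiv, added slowly), 10% aq KOH, pyridine, 5 °C to rt; bring to pH 7-8, wash with Et2O (returns unreacted 5), evaporate, extract the salt with hot EtOH
Reagents that add atoms: potassium peroxodisulfate, [K+].[K+].[O-]S(=O)(=O)OOS(=O)(=O)[O-]
Why: In the Elbs persulfate oxidation the phenoxide attacks a peroxide oxygen through its para carbon, here the only free position para to the phenol, and the di-ortho-substituted benzoate next to a phenoxide should resist saponification at room temperature.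

Step 5
Reactants: 6 potassium 3-(benzyloxycarbonyl)-4-hydroxy-6-methoxy-2-pentylphenyl sulfate
Product: 8 benzyl 6-benzyloxy-3-hydroxy-4-methoxy-2-pentylbenzoate, via benzylated aryl sulfate 7 (not isolated)
Conditions: BnBr (1.5 equiv), K2CO3, DMF, 50 °C; filter and concentrate; then 2 M aq HCl, THF, 65 °C
Reagents that add atoms: benzyl bromide, BrCc1ccccc1
Why: The sulfate monoester anion is inert to benzyl bromide and masks the new oxygen while the chelated phenol undergoes Williamson benzylation (the known alkylate-then-hydrolyse variant of the Elbs procedure), after which warm dilute acid cleaves the aryl sulfate but not the benzyl ether or the hindered benzyl ester; any carboxylate formed by saponification in step 4 is re-esterified here.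

Step 6
Reactants: 9 cyclohexane-1,3-dione
Product: 10 3-chlorocyclohex-2-en-1-one
Conditions: (COCl)2, DMF (cat.), CH2Cl2, 0 °C to rt
Reagents that add atoms: oxalyl chloride, ClC(=O)C(=O)Cl
Why: The enol of the vinylogous acid is activated by the Vilsmeier-type chloroiminium species and displaced by chloride, the standard preparation of this vinylogous acid chloride.

Step 7
Reactants: 8 benzyl 6-benzyloxy-3-hydroxy-4-methoxy-2-pentylbenzoate; 10 3-chlorocyclohex-2-en-1-one
Product: 11 benzyl 6-benzyloxy-4-methoxy-3-[(3-oxocyclohex-1-en-1-yl)oxy]-2-pentylbenzoate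
Conditions: K2CO3, DMF, 60 °C
Reagents that add atoms: none
Why: Conjugate addition of the phenoxide to the beta-chloroenone and loss of chloride (addition-elimination) takes place at an unhindered sp2 carbon, so the crowding around the ring B phenol matters little.

Step 8
Reactants: 11 benzyl 6-benzyloxy-4-methoxy-3-[(3-oxocyclohex-1-en-1-yl)oxy]-2-pentylbenzoate
Product: 12 benzyl 6-benzyloxy-4-methoxy-2-pentyl-3-[(3-trimethylsilyloxycyclohexa-1,3-dien-1-yl)oxy]benzoate
Conditions: LiN(i-Pr)2 (1.1 equiv), Me3SiCl (1.5 equiv, present from the start), THF, -78 °C to 0 °C; pentane, filtration under Ar, used crude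
Reagents that add atoms: chlorotrimethylsilane, C[Si](C)(C)Cl
Why: Kinetic deprotonation of the vinylogous ester occurs at the alpha' methylene and not at the gamma position, and O-silylation of the cross-conjugated enolate gives the 1-aryloxy-3-silyloxy diene as in the preparation of Danishefsky-type dienes, while the hindered benzyl ester and the benzylic positions are much less acidic and are left alone.

Step 9
Reactants: 12 benzyl 6-benzyloxy-4-methoxy-2-pentyl-3-[(3-trimethylsilyloxycyclohexa-1,3-dien-1-yl)oxy]benzoate; 13 methyl oct-2-ynoate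
Product: 16 benzyl 6-benzyloxy-3-(5-hydroxy-2-methoxycarbonyl-3-pentylphenoxy)-4-methoxy-2-pentylbenzoate, via bicyclo[2.2.2]octadiene adduct 14 (not isolated), via aryl trimethylsilyl ether 15 (not isolated)
Conditions: 13 (5 equiv, neat), 185 °C, sealed tube, Ar; then 1 M aq HCl, THF, rt
Reagents that add atoms: none
Why: The electron-rich diene of 12 adds across the triple bond of 13 in a thermal normal-demand [4+2] cycloaddition to give bicyclo[2.2.2]octadiene 14, which at the same temperature expels its saturated two-carbon bridge as ethylene by retro-Diels-Alder reaction, aromatisation driving the sequence. This is the Alder-Rickert reaction, known for 1-alkoxy-3-trimethylsilyloxycyclohexa-1,3-dienes and alk-2-ynoates as a route to 2-alkyl-4-hydroxy-6-alkoxybenzoates. Ring A is closed by the intermolecular cycloaddition itself, its six carbons being the four diene carbons and the two alkyne carbons, with C6-C1 and C2-C3 as the new bonds (ring A numbering, C1 bearing the ester). The two bridgehead stereocentres of 14 are racemic and vanish on aromatisation, so no stereocontrol is needed. The required selectivity is regiochemical: the CH terminus of the silyl enol ether, toward which both oxygen donors push electron density, bonds to the pentyl-bearing beta carbon of the ynoate, which places the ester carbon next to the aryloxy-bearing carbon. Dilute acid on work-up cleaves aryl silyl ether 15 to the free C4 phenol and leaves the benzyl groups and both esters intact.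

Step 10
Reactants: 16 benzyl 6-benzyloxy-3-(5-hydroxy-2-methoxycarbonyl-3-pentylphenoxy)-4-methoxy-2-pentylbenzoate
Product: 1 epiphorellic acid 1
Conditions: H2 (1 atm), Pd/C (10 wt% Pd on carbon), EtOAc, rt
Reagents that add atoms: none
Why: Catalytic hydrogenolysis cleaves the benzyl ester and the benzyl ether together, while the methyl ester, the diaryl ether and the arenes are untouched under these conditions.

**Compound list**

1 | epiphorellic acid 1, 6-hydroxy-3-(5-hydroxy-2-methoxycarbonyl-3-pentylphenoxy)-4-methoxy-2-pentylbenzoic acid | CCCCCc1cc(O)cc(Oc2c(OC)cc(O)c(C(=O)O)c2CCCCC)c1C(=O)OC | target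
2 | olivetol, 5-pentylbenzene-1,3-diol | CCCCCc1cc(O)cc(O)c1 | starting material
3 | olivetolic acid, 2,4-dihydroxy-6-pentylbenzoic acid | CCCCCc1cc(O)cc(O)c1C(=O)O | intermediate
4 | benzyl 2,4-dihydroxy-6-pentylbenzoate | CCCCCc1cc(O)cc(O)c1C(=O)OCc1ccccc1 | intermediate
5 | benzyl 2-hydroxy-4-methoxy-6-pentylbenzoate | CCCCCc1cc(OC)cc(O)c1C(=O)OCc1ccccc1 | intermediate
6 | potassium 3-(benzyloxycarbonyl)-4-hydroxy-6-methoxy-2-pentylphenyl sulfate | CCCCCc1c(OS(=O)(=O)[O-])c(OC)cc(O)c1C(=O)OCc1ccccc1.[K+] | intermediate
7 | potassium 4-benzyloxy-3-(benzyloxycarbonyl)-6-methoxy-2-pentylphenyl sulfate (formed in the flask) | CCCCCc1c(OS(=O)(=O)[O-])c(OC)cc(OCc2ccccc2)c1C(=O)OCc1ccccc1.[K+] | intermediate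
8 | benzyl 6-benzyloxy-3-hydroxy-4-methoxy-2-pentylbenzoate | CCCCCc1c(O)c(OC)cc(OCc2ccccc2)c1C(=O)OCc1ccccc1 | intermediate
9 | cyclohexane-1,3-dione | O=C1CCCC(=O)C1 | starting material
10 | 3-chlorocyclohex-2-en-1-one | O=C1C=C(Cl)CCC1 | intermediate
11 | benzyl 6-benzyloxy-4-methoxy-3-[(3-oxocyclohex-1-en-1-yl)oxy]-2-pentylbenzoate | O=C1C=C(Oc2c(OC)cc(OCc3ccccc3)c(C(=O)OCc3ccccc3)c2CCCCC)CCC1 | intermediate
12 | benzyl 6-benzyloxy-4-methoxy-2-pentyl-3-[(3-trimethylsilyloxycyclohexa-1,3-dien-1-yl)oxy]benzoate | C[Si](C)(C)OC1=CCCC(Oc2c(OC)cc(OCc3ccccc3)c(C(=O)OCc3ccccc3)c2CCCCC)=C1 | intermediate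
13 | methyl oct-2-ynoate | CCCCCC#CC(=O)OC | starting material
14 | methyl 1-[4-benzyloxy-3-(benzyloxycarbonyl)-6-methoxy-2-pentylphenoxy]-3-pentyl-5-(trimethylsilyloxy)bicyclo[2.2.2]octa-2,5-diene-2-carboxylate (racemic, bridgehead configurations fixed by the bicycle, formed in the flask) | COC(=O)C1=C(CCCCC)C2CCC1(Oc3c(OC)cc(OCc4ccccc4)c(C(=O)OCc4ccccc4)c3CCCCC)C=C2O[Si](C)(C)C | intermediate
15 | benzyl 6-benzyloxy-4-methoxy-3-[2-methoxycarbonyl-3-pentyl-5-(trimethylsilyloxy)phenoxy]-2-pentylbenzoate (formed in the flask) | CCCCCc1cc(O[Si](C)(C)C)cc(Oc2c(OC)cc(OCc3ccccc3)c(C(=O)OCc3ccccc3)c2CCCCC)c1C(=O)OC | intermediate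
16 | benzyl 6-benzyloxy-3-(5-hydroxy-2-methoxycarbonyl-3-pentylphenoxy)-4-methoxy-2-pentylbenzoate | CCCCCc1cc(O)cc(Oc2c(OC)cc(OCc3ccccc3)c(C(=O)OCc3ccccc3)c2CCCCC)c1C(=O)OC | intermediate

**Step count**

Total: 10 steps. Longest linear sequence: 9 steps (steps 1-5 and 7-10 from olivetol 2); step 6 is a one-step side branch.

**Steps most likely to fail**

1. Step 9. The bimolecular cycloaddition of the internal alkynoate may be slow at the temperature the silyl dienol ether tolerates. Thermal 1,5-hydrogen shifts could then scramble the diene, or desilylation could outrun ring formation. The fallback sets out from 12 and returns at 16, using a dienophile of higher reactivity and lower oxidation level. Diene 12 and commercial oct-2-ynal in toluene at about 80 °C should give the racemic bicyclic aldehyde adduct 1-[4-benzyloxy-3-(benzyloxycarbonyl)-6-methoxy-2-pentylphenoxy]-3-pentyl-5-(trimethylsilyloxy)bicyclo[2.2.2]octa-2,5-diene-2-carbaldehyde F1 before the diene can isomerise. Heating to about 150 °C then expels ethylene to give benzyl 6-benzyloxy-3-[2-formyl-3-pentyl-5-(trimethylsilyloxy)phenoxy]-4-methoxy-2-pentylbenzoate F2. Dilute aqueous HCl in THF desilylates this to benzyl 6-benzyloxy-3-(2-formyl-5-hydroxy-3-pentylphenoxy)-4-methoxy-2-pentylbenzoate F3. Pinnick oxidation (NaClO2, NaH2PO4, 2-methylbut-2-ene, t-BuOH/water) should give 2-[4-benzyloxy-3-(benzyloxycarbonyl)-6-methoxy-2-pentylphenoxy]-4-hydroxy-6-pentylbenzoic acid F4. Alkylation of its carboxylate with MeI and KHCO3 in DMF leads to 16.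

2. Step 4. The persulfate hydroxylation may stop at low conversion, over-oxidise the product, or be accompanied by saponification of the benzyl ester in the aqueous alkali. The fallback sets out from 5 and returns at 11, replacing the sulfate route by a quinone route. Teuber oxidation of 5 with Fremy's salt (KSO3)2NO in buffered aqueous acetone should give benzyl 4-methoxy-3,6-dioxo-2-pentylcyclohexa-1,4-diene-1-carboxylate F5. Reduction with Na2S2O4 gives benzyl 2,5-dihydroxy-4-methoxy-6-pentylbenzoate F6. Under argon with K2CO3 in acetone, the non-chelated 5-hydroxyl should react selectively with chloroenone 10 to give benzyl 6-hydroxy-4-methoxy-3-[(3-oxocyclohex-1-en-1-yl)oxy]-2-pentylbenzoate F7. Benzylation of the remaining chelated phenol (BnBr, K2CO3, DMF, 60 °C) gives 11.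

3. Step 1. Carboxylation may occur partly at the position between the two hydroxyls, and the salicylic acid may lose CO2 again during the acidic quench. The fallback sets out from 2 and returns at 5, introducing the carboxyl carbon as an aldehyde. Vilsmeier-Haack formylation of 2 (POCl3, DMF) proceeds through [(2,4-dihydroxy-6-pentylphenyl)methylidene]dimethylammonium chloride F8, which is hydrolysed on aqueous work-up to 2,4-dihydroxy-6-pentylbenzaldehyde F9. Selective methylation of the non-chelated hydroxyl (MeI, K2CO3, acetone) gives 2-hydroxy-4-methoxy-6-pentylbenzaldehyde F10. Oxidation with NaClO2 and sulfamic acid in aqueous dioxane gives 2-hydroxy-4-methoxy-6-pentylbenzoic acid F11. Benzylation of the carboxylate (BnBr, KHCO3, DMF) gives 5.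

Further compounds
F1 | step 9 | 1-[4-benzyloxy-3-(benzyloxycarbonyl)-6-methoxy-2-pentylphenoxy]-3-pentyl-5-(trimethylsilyloxy)bicyclo[2.2.2]octa-2,5-diene-2-carbaldehyde (racemic) | O=CC1=C(CCCCC)C2CCC1(Oc3c(OC)cc(OCc4ccccc4)c(C(=O)OCc4ccccc4)c3CCCCC)C=C2O[Si](C)(C)C
F2 | step 9 | benzyl 6-benzyloxy-3-[2-formyl-3-pentyl-5-(trimethylsilyloxy)phenoxy]-4-methoxy-2-pentylbenzoate | CCCCCc1cc(O[Si](C)(C)C)cc(Oc2c(OC)cc(OCc3ccccc3)c(C(=O)OCc3ccccc3)c2CCCCC)c1C=O
F3 | step 9 | benzyl 6-benzyloxy-3-(2-formyl-5-hydroxy-3-pentylphenoxy)-4-methoxy-2-pentylbenzoate | CCCCCc1cc(O)cc(Oc2c(OC)cc(OCc3ccccc3)c(C(=O)OCc3ccccc3)c2CCCCC)c1C=O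
F4 | step 9 | 2-[4-benzyloxy-3-(benzyloxycarbonyl)-6-methoxy-2-pentylphenoxy]-4-hydroxy-6-pentylbenzoic acid | CCCCCc1cc(O)cc(Oc2c(OC)cc(OCc3ccccc3)c(C(=O)OCc3ccccc3)c2CCCCC)c1C(=O)O
F5 | step 4 | benzyl 4-methoxy-3,6-dioxo-2-pentylcyclohexa-1,4-diene-1-carboxylate | CCCCCC1=C(C(=O)OCc2ccccc2)C(=O)C=C(OC)C1=O
F6 | step 4 | benzyl 2,5-dihydroxy-4-methoxy-6-pentylbenzoate | CCCCCc1c(O)c(OC)cc(O)c1C(=O)OCc1ccccc1
F7 | step 4 | benzyl 6-hydroxy-4-methoxy-3-[(3-oxocyclohex-1-en-1-yl)oxy]-2-pentylbenzoate | O=C1C=C(Oc2c(OC)cc(O)c(C(=O)OCc3ccccc3)c2CCCCC)CCC1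
F8 | step 1 | [(2,4-dihydroxy-6-pentylphenyl)methylidene]dimethylammonium chloride | CCCCCc1cc(O)cc(O)c1C=[N+](C)C.[Cl-]
F9 | step 1 | 2,4-dihydroxy-6-pentylbenzaldehyde | CCCCCc1cc(O)cc(O)c1C=O
F10 | step 1 | 2-hydroxy-4-methoxy-6-pentylbenzaldehyde | CCCCCc1cc(OC)cc(O)c1C=O
F11 | step 1 | 2-hydroxy-4-methoxy-6-pentylbenzoic acid | CCCCCc1cc(OC)cc(O)c1C(=O)O
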